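**Retrosynthetic overview**
1. Target 8 ⇒ seco acid 7 (32-hydroxydotriacontanoic acid): the only ring is opened at the lactone acyl C1–O bond. Forward, the free ω-hydroxy acid is closed through an enzyme-bound O-acyl-serine ester, the way a thioesterase releases a macrolactone.
2. 7 ⇒ 2 + 3: the chain is cut at C16–C17. Forward, a Cu-catalysed sp3–sp3 coupling joins the Grignard reagent of silyl ether 2 to the magnesium carboxylate of 16-bromohexadecanoic acid 3, with desilylation in the work-up.
3. 2 ⇒ 1 (16-bromohexadecan-1-ol) by O-silylation.
4. Ring order: one ring, formed in the last step.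

Assumption: the SMILES is read as one lactone C=O plus 31 CH2 groups (C32H62O2, 33-membered ring); it has no stereocentre, so the compound is achiral and there is no enantiomer to select.

**Route**

Step 1
Reactants: 1 16-bromohexadecan-1-ol
Product: 2 tert-butyl[(16-bromohexadecyl)oxy]dimethylsilane
Conditions: TBSCl (1.1 equiv), imidazole (1.5 equiv), CH2Cl2, 0 °C → rt, 2 h
Reagents that add atoms: tert-butyldimethylsilyl chloride (TBSCl), CC(C)(C)[Si](C)(C)Cl
Why: Imidazole-promoted O-silylation (TBS protection) masks the only acidic proton so that the primary bromide can later be converted into a Grignard reagent; no stereocentre is involved.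

Step 2
Reactants: 2 tert-butyl[(16-bromohexadecyl)oxy]dimethylsilane; 3 16-bromohexadecanoic acid
Product: 7 32-hydroxydotriacontanoic acid, via Grignard reagent 4 (not isolated), via chloromagnesium carboxylate 5 (not isolated), via silyl ether acid 6 (not isolated)
Conditions: (i) 2 (1.5 equiv), Mg (I2 cat.), THF, 45 °C; (ii) 3, MeMgCl (1.0 equiv), THF, −20 °C; (iii) add 4 to 5, Li2CuCl4 (3 mol %), THF–NMP, −20 °C → rt; (iv) 2 M aq HCl, THF, 50 °C, 3 h
Reagents that add atoms: none
Why: In this Kochi-type Cu-catalysed Grignard/alkyl bromide cross-coupling the magnesium carboxylate is inert to RMgX at low temperature while the cuprate formed from 4 displaces the primary bromide of 5, and the aqueous HCl quench also hydrolyses the primary TBS ether, so the 16 + 16 carbons give the C32 seco acid in one operation with no stereocentre formed.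

Step 3
Reactants: 7 32-hydroxydotriacontanoic acid
Product: 8 oxacyclotritriacontan-2-one (dotriacontan-32-olide)
Conditions: Novozym 435 (immobilised Candida antarctica lipase B, 50 wt %), 4 Å MS, toluene (2 mM), 75 °C, 48 h
Reagents that add atoms: none
Why: Lipase-catalysed macrolactonization, a reaction type known for C15–C16 ω-hydroxy acids and for cyclodepolymerization of polyesters and here stretched to C32, acylates the active-site serine with the free acid and lets the ω-OH intercept this acyl-enzyme as in thioesterase cyclorelease, and at 2 mM with water removal the ring–chain equilibrium of the strain-free 33-membered ring favours the monomeric lactone; no stereocentre is involved.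

**Compound list**
1 | 16-bromohexadecan-1-ol | OCCCCCCCCCCCCCCCCBr | starting material
2 | tert-butyl[(16-bromohexadecyl)oxy]dimethylsilane | CC(C)(C)[Si](C)(C)OCCCCCCCCCCCCCCCCBr | intermediate
3 | 16-bromohexadecanoic acid | OC(=O)CCCCCCCCCCCCCCCBr | starting material
4 | {16-[(tert-butyldimethylsilyl)oxy]hexadecyl}magnesium bromide | CC(C)(C)[Si](C)(C)OCCCCCCCCCCCCCCCC[Mg]Br | intermediate
5 | chloromagnesium 16-bromohexadecanoate | Cl[Mg]OC(=O)CCCCCCCCCCCCCCCBr | intermediate
6 | 32-[(tert-butyldimethylsilyl)oxy]dotriacontanoic acid | CC(C)(C)[Si](C)(C)OCCCCCCCCCCCCCCCCCCCCCCCCCCCCCCCC(=O)O | intermediate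
7 | 32-hydroxydotriacontanoic acid | OCCCCCCCCCCCCCCCCCCCCCCCCCCCCCCCC(=O)O | intermediate
8 | oxacyclotritriacontan-2-one (dotriacontan-32-olide), achiral | O=C1CCCCCCCCCCCCCCCCCCCCCCCCCCCCCCCO1 | target

**Step count and risks**
Total step count: 3. Longest linear sequence: 3 (1 → 2 → 7 → 8); 3 enters unchanged in step 2.

Most likely to fail is step 3. The C32 acid may be a poor substrate for the lipase, or the material may end up as linear oligoesters and the 66-membered diolide. The fallback sets out from 7 and comes back to the route at 8. Compound 7 is treated with 2,2'-dipyridyl disulfide and PPh3 (THF–toluene, 50 °C) to give S-(pyridin-2-yl) 32-hydroxydotriacontanethioate F1. This is added by syringe pump over 12 h to refluxing xylene (final 1 mM) and closes to 8 by double-activation thioester macrolactonization. That replaces catalytic enzymatic equilibration with stoichiometric kinetic activation of the acyl group.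

Second is step 2. Formation of the waxy C16 Grignard reagent may be accompanied by Wurtz dimerisation, and the C16 carboxylate salt may be too insoluble at −20 °C to couple cleanly. The fallback sets out from 2 and comes back to the route at 6. Compound 2 is heated with sodium benzenesulfinate (DMF, 80 °C) to give tert-butyldimethyl{[16-(phenylsulfonyl)hexadecyl]oxy}silane F2. n-BuLi (THF, −78 °C) converts it into {16-[(tert-butyldimethylsilyl)oxy]-1-(phenylsulfonyl)hexadecyl}lithium F3. F3 is alkylated with 5 (made from 3 and MeMgCl as in step 2; THF–DMPU, −78 °C → rt) and mild acidification gives 32-[(tert-butyldimethylsilyl)oxy]-17-(phenylsulfonyl)dotriacontanoic acid F4 (racemic at C17, a centre that is removed again). Reductive desulfonylation (Mg, MeOH–THF, 50 °C) then delivers 6, which the HCl treatment of step 2 converts into 7.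

Third is step 1. It is the least risky, but imidazole can N-alkylate the primary bromide on long reaction times. The fallback sets out from 1 and comes back to the route at 7 without any protecting group. Compound 1 is deprotonated with MeMgCl (THF, −20 °C) to chloromagnesium 16-bromohexadecan-1-olate F5. Magnesium insertion (THF, 50 °C) gives the alkoxide-bearing Grignard reagent [16-(chloromagnesiooxy)hexadecyl]magnesium bromide F6. F6 is coupled with 5 under the Li2CuCl4 conditions of step 2, and acidic work-up gives 7 directly.

**Further compounds**
F1 | step 3 | S-(pyridin-2-yl) 32-hydroxydotriacontanethioate | OCCCCCCCCCCCCCCCCCCCCCCCCCCCCCCCC(=O)Sc1ccccn1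
F2 | step 2 | tert-butyldimethyl{[16-(phenylsulfonyl)hexadecyl]oxy}silane | CC(C)(C)[Si](C)(C)OCCCCCCCCCCCCCCCCS(=O)(=O)c1ccccc1
F3 | step 2 | {16-[(tert-butyldimethylsilyl)oxy]-1-(phenylsulfonyl)hexadecyl}lithium | CC(C)(C)[Si](C)(C)OCCCCCCCCCCCCCCCC([Li])S(=O)(=O)c1ccccc1
F4 | step 2 | 32-[(tert-butyldimethylsilyl)oxy]-17-(phenylsulfonyl)dotriacontanoic acid (racemic) | CC(C)(C)[Si](C)(C)OCCCCCCCCCCCCCCCC(CCCCCCCCCCCCCCCC(=O)O)S(=O)(=O)c1ccccc1
F5 | step 1 | chloromagnesium 16-bromohexadecan-1-olate | Cl[Mg]OCCCCCCCCCCCCCCCCBr
F6 | step 1 | [16-(chloromagnesiooxy)hexadecyl]magnesium bromide | Cl[Mg]OCCCCCCCCCCCCCCCC[Mg]Br
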